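(The earlier runs and the new flask stem from a simulated flask with made-up constants, and the scatter is random.)

Every G in a flask came across from Z, so the gas taken up equals the G dissolved plus the G already reacted. Z is held at constant pressure, so 1.7 mM is its saturation level and not a charge, while J, at 20 mM in the asked flask, is the finite reagent. I therefore write the balance of the gas taken up and hold it against that J.

| setting | maple | larch | flask |
|---|---|---|---|
| J | 20 mM | 40 mM | 20 mM |
| Z | 1.7 mM (held) | 1.7 mM (held) | 1.7 mM (held) |
| remark | the very flask that is asked about, followed so far | run made earlier |  |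
| time |  |  | 8.0 min |

- maple (time / s: E / %, J / %): 10.0: 0, 100; 20.0: 2, 95; 30.0: 6, 98; 50.0: 7, 92; 80.0: 11, 89; 90.0: 12, 86
- larch (time / min: E / %, J / %): 0.667: 3, 97; 1.00: 4, 92; 2.00: 10, 89; 3.00: 14, 86; 5.00: 14, 80; 8.00: 14, 74

(scatter of a reading: 1.5 percentage points)

- E at 8.0 min, in percent of the J charged
- concentration of G in solution at 8.0 min, in percent of saturation

- the numbers in the tables scatter with a standard deviation of 1.5 percentage points
- at the start none of Z is in solution
- G is what Z becomes in solution

Early E gives 1.60 mM min⁻¹ in maple but 2.00 mM min⁻¹ in larch, which has twice the J. I treat crossing and reaction as resistances in series, 1/rate = a + b/[J]. These two readings then give my gas ceiling, the uptake rate with [G] held at zero, where the crossing is the rate-limiting step: 2.67 mM min⁻¹. Its time constant is 0.637 min.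

This gives two extreme versions of the asked flask. If G is used at once, uptake by 8.0 min reaches 21.4 mM, more than the 20 mM of J, and E could take up all the J. If nothing uses G, [G] fills to 1.7 mM within a time of order 0.637 min, and uptake ends there.

Larch lies between: E stands at 14% while J still falls by 0.960 mM min⁻¹. Setting that drain against the ceiling, I put [G] in the asked flask near 64.0% of saturation. I put E between 14%, if the stop scales with the charge, and 28.0%, if it is a fixed concentration.

The forecast says “This looks like a concentration cap” and gives 27% and 60%, so its [G] lies below mine.

The flask gives 15.7% and 68.3%.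

    G + E → Q (k = 2.55 M⁻¹ s⁻¹)
    J + G ⇌ E (K = 220 M⁻¹, k = 6.40 M⁻¹ s⁻¹)
    Z ⇌ G, rate k3*(csat - [G]) (kL = 0.0323 s⁻¹)

Each E holds one G and each Q holds two, so the asked flask has taken up 11.4 mM by 8.0 min, which is 53.4% of what my ceiling allows. The neighbour with 80 mM of J runs for the same time against the same ceiling. It holds E at 11.5% and Q at 5.58% of its own charge, so its uptake is 18.8 mM, or 88.0% of the allowance, and its [G] stands at 0.672 mM.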